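**Retrosynthetic overview**

- Labels and feature: ring A is the sulfated ring (its carbon 1 is bonded to ring B, its carbon 2 bears the sulfate); ring B is the central ring (B1 bonded to ring A; OH on B2, B4, B6; H on B3; B5 bonded to C1 of ring C). On ring B the oxygen-bearing carbons B2, B4, B6 alternate with B1, B3, B5, so the ring divides into a two-carbon ynol ether (B1–B2, carrying ring A) and a four-carbon 2-alkoxyvinylketene (B3–B6, carrying ring C).
- End game: target 28 ⇐ sodium sulfate 26 ⇐ ring A phenol 25 ⇐ octabenzyl ether 24 ⇐ terphenyl phenol 22 (protonation, hydrogenolysis, sulfation, acetal removal, silyl-to-benzyl exchange).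
- Key disconnection: 22 ⇐ diazoketone 10 + siloxyalkyne 17 by a photochemical Wolff / [2+2] / 4π-opening / 6π-closure cascade forming B3–B4, B6–B1, B2–B3 and B5–B6. Ring B is the only ring made; rings A and C are bought as phloroglucinol derivatives and no aryl–aryl coupling is used.
- Fragments: 10 ⇐ methyl ketone 8 (diazo transfer) ⇐ enamide 7 ⇐ aldol of aldehyde 2 with glycolate Weinreb amide 3; 17 ⇐ alkyne 14 (acetylide oxidation, O-silylation) ⇐ aldehyde 13 ⇐ ortho-formylation of phenol 11.

Key step: step 10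

Remark: the target has no stereocentre; the axis between ring A and ring B bears four ortho oxygens and is unsymmetrical at both ends, but the target gives no axial descriptor, so all biaryl compounds are taken as racemic about that axis.
Remark: the target is drawn as the free hydrogen sulfate, which is acid-labile; it is carried as the sodium salt and protonated only in the last operation.
Remark: the diazoketone is made by diazo transfer to a methyl ketone, because acylation of a diazoalkane by an α,β-unsaturated acid chloride competes with dipolar cycloaddition to the alkene.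

**Route**

Step 1
Reactants: 1 2,4,6-trihydroxybenzaldehyde
Product: 2 2,4,6-tris(benzyloxy)benzaldehyde
Conditions: BnBr (3.5 equiv), K2CO3, DMF, 60 °C
Reagents that add atoms: benzyl bromide, BrCc1ccccc1
Why: Williamson ether synthesis in which the three phenoxides are O-benzylated in a dipolar aprotic solvent, the two hydrogen-bonded ortho hydroxyls reacting last, hence the excess of reagent and mild heating.

Step 2
Reactants: 2 2,4,6-tris(benzyloxy)benzaldehyde; 3 2-(benzyloxy)-N-methoxy-N-methylacetamide
Product: 5 2-(benzyloxy)-3-hydroxy-N-methoxy-N-methyl-3-[2,4,6-tris(benzyloxy)phenyl]propanamide (racemic syn/anti mixture), via lithium enolate 4 (not isolated)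
Conditions: LiN(iPr)2, THF, −78 °C; then 2, −78 °C; NH4Cl quench at −78 °C
Reagents that add atoms: none
Why: Directed aldol addition of the chelated lithium enolate 4 to the non-enolisable aldehyde 2, protonated cold to forestall retro-aldol cleavage; the two new stereocentres form without control and are both removed in step 3.

Step 3
Reactants: 5 the aldol adduct
Product: 7 (Z)-2-(benzyloxy)-N-methoxy-N-methyl-3-[2,4,6-tris(benzyloxy)phenyl]prop-2-enamide, via benzylic mesylate 6 (not isolated)
Conditions: MsCl, Et3N, CH2Cl2, 0 °C; then DBU, 25 °C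
Reagents that add atoms: none
Why: Mesylation and base-induced β-elimination, made easy by the trialkoxyaryl ring that stabilises positive charge at the benzylic carbon, should give the trisubstituted alkene mainly as the Z isomer, in which ring C lies trans to the amide carbonyl.

Step 4
Reactants: 7 the (Z)-enamide
Product: 8 (Z)-3-(benzyloxy)-4-[2,4,6-tris(benzyloxy)phenyl]but-3-en-2-one
Conditions: MeMgBr, THF, 0 °C; NH4Cl work-up
Reagents that add atoms: methylmagnesium bromide, C[Mg]Br
Why: Weinreb ketone synthesis, in which the chelated tetrahedral magnesium adduct stops the addition at the ketone stage and the hindered β-aryl alkene resists conjugate addition.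

Step 5
Reactants: 8 the methyl ketone
Product: 10 (Z)-3-(benzyloxy)-1-diazo-4-[2,4,6-tris(benzyloxy)phenyl]but-3-en-2-one, via trifluoroacetyl ketone 9 (not isolated)
Conditions: LiN(SiMe3)2, THF, −78 °C; CF3CO2CH2CF3; aq HCl work-up; then crude 9, 4-AcNHC6H4SO2N3, Et3N, H2O, MeCN, 25 °C
Reagents that add atoms: 4-acetamidobenzenesulfonyl azide, CC(=O)Nc1ccc(cc1)S(=O)(=O)N=[N+]=[N-]
Why: Detrifluoroacetylative diazo transfer, in which the methyl group (the only enolisable position) is trifluoroacetylated and the activated 1,3-diketone 9 accepts the diazo group from the sulfonyl azide with loss of the trifluoroacetyl group.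

Step 6
Reactants: 11 3,5-bis(benzyloxy)phenol
Product: 12 2,4-bis(benzyloxy)-6-hydroxybenzaldehyde
Conditions: MgCl2, Et3N, (CH2O)n, MeCN, 80 °C
Reagents that add atoms: paraformaldehyde (as formaldehyde), C=O
Why: Magnesium-mediated ortho-formylation (Casnati–Skattebøl), in which formaldehyde is delivered within the magnesium phenoxide only to the carbon ortho to the hydroxyl and a second formaldehyde oxidises the benzylic alkoxide to the aldehyde.

Step 7
Reactants: 12 2,4-bis(benzyloxy)-6-hydroxybenzaldehyde
Product: 13 2,4-bis(benzyloxy)-6-(methoxymethoxy)benzaldehyde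
Conditions: NaH, MOMCl, DMF, 0 → 25 °C
Reagents that add atoms: chloromethyl methyl ether, COCCl
Why: O-alkylation of the sodium phenoxide by the chloromethyl ether (Williamson type), with NaH breaking the hydrogen bond to the aldehyde.

Step 8
Reactants: 13 2,4-bis(benzyloxy)-6-(methoxymethoxy)benzaldehyde
Product: 14 1,5-bis(benzyloxy)-2-ethynyl-3-(methoxymethoxy)benzene
Conditions: MeCOC(N2)P(O)(OMe)2, K2CO3, MeOH/THF, 25 °C
Reagents that add atoms: dimethyl (1-diazo-2-oxopropyl)phosphonate, CC(=O)C(=[N+]=[N-])P(=O)(OC)OC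
Why: Seyferth–Gilbert homologation in the Ohira–Bestmann form, in which methanolysis releases dimethyl (diazomethyl)phosphonate that olefinates the aldehyde and loses nitrogen with a 1,2-hydrogen shift to the alkyne under conditions mild enough for the acetal and the benzyl ethers.

Step 9
Reactants: 14 the terminal alkyne
Product: 17 triisopropyl({[2,4-bis(benzyloxy)-6-(methoxymethoxy)phenyl]ethynyl}oxy)silane, via lithium acetylide 15 (not isolated), via lithium ynolate 16 (not isolated)
Conditions: LiN(SiMe3)2, THF, −78 °C; LiOOtBu (from t-BuOOH and LiN(SiMe3)2), −78 → 0 °C; iPr3SiOTf, −78 → 0 °C; filtration through Et3N-deactivated silica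
Reagents that add atoms: tert-butyl hydroperoxide, CC(C)(C)OO; triisopropylsilyl trifluoromethanesulfonate, CC(C)[Si](OS(=O)(=O)C(F)(F)F)(C(C)C)C(C)C
Why: Julia oxidation of an acetylide, in which 15 attacks the peroxide oxygen of LiOOtBu to give ynolate 16, which the bulky silyl triflate should trap on oxygen and not on the aryl-shielded carbon.

Step 10
Reactants: 10 the diazoketone; 17 the siloxyalkyne
Product: 22 terphenyl phenol (ring B: free OH at B6; OSi(iPr)3 at B2; OBn at B4; ring A on B1 carrying its methoxymethyl ether; ring C on B5), via vinylketene 18 (not isolated), via vinylcyclobutenone 19 (not isolated), via dienylketene 20 (not isolated), via cyclohexadienone 21 (not isolated)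
Conditions: hν (365 nm), 17 (2 equiv), degassed toluene, 25 °C, slow addition of 10; then 100 °C
Reagents that add atoms: none
Why: Light expels N2 from 10 with a 1,2-shift of the alkoxyvinyl group to the diazo carbon (Wolff rearrangement, B3–B4) to give vinylketene 18, whose C=C=O unit adds across the triple bond of 17 in a [2+2] cycloaddition (B6–B1 and B3–B2) to give vinylcyclobutenone 19; on warming, 19 opens by 4π electrocyclic cleavage of the B6–B3 bond to dienylketene 20, which closes by 6π electrocyclisation (B6–B5) to cyclohexadienone 21 and enolises to phenol 22. The closest known reaction is the Danheiser benzannulation in its photochemical diazoketone form with triisopropylsiloxyalkynes. Ring B, the only ring closed, is formed by 6π electrocyclic closure of the dienylketene, the four-membered ring from the [2+2] step being opened again on the way. No stereocentre is created in 22, since the sp3 centres of 19 and 21 are lost on ring opening and enolisation and the axis between ring A and ring B forms as the racemate. The step needs regioselectivity in the [2+2] addition, secured by the polarity match between the electrophilic ketene carbonyl carbon (B6) and the nucleophilic aryl-bearing carbon of the ynol ether (B1), which places the silyloxy group at B2; it also needs capture of 18 before it dimerises, secured by photon-limited release of the ketene into two equivalents of 17 at a wavelength that 10 but not 17 should absorb. The two ortho benzyloxy groups of ring C block a competing 6π closure of 18 onto ring C, and the Z alkene keeps ring C on the outside of the closing triene.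

Step 11
Reactants: 22 the terphenyl phenol
Product: 24 octabenzyl ether (OBn at B2 and B6; ring A methoxymethyl ether retained), via ring B diol 23 (not isolated)
Conditions: Bu4NF, THF, 0 °C; then BnBr, Cs2CO3, DMF, 50 °C
Reagents that add atoms: benzyl bromide, BrCc1ccccc1
Why: Fluoride cleaves the aryl silyl ether and both ring B phenoxides are then O-benzylated under Williamson conditions in a dipolar aprotic solvent, which should disfavour C-alkylation at B3.

Step 12
Reactants: 24 the octabenzyl ether
Product: 25 ring A phenol (free OH ortho to the bond to ring B; eight benzyl ethers retained)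
Conditions: HCl (cat.), MeOH/THF, 45 °C
Reagents that add atoms: none
Why: Acid-catalysed acetal solvolysis that passes the methoxymethyl group to methanol as dimethoxymethane, while aryl benzyl ethers are inert to dilute HCl at this temperature.

Step 13
Reactants: 25 the ring A phenol
Product: 26 sodium ring A sulfate of the octabenzyl terphenyl
Conditions: SO3·pyridine, pyridine, 55 °C; then aq NaHCO3
Reagents that add atoms: sulfur trioxide–pyridine complex, O=S(=O)=O.c1ccncc1; sodium hydrogen carbonate, [Na+].OC([O-])=O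
Why: O-Sulfonation of the only free phenol by the sulfur trioxide–pyridine complex, followed by exchange to the sodium salt, which avoids pyridine in the hydrogenolysis.

Step 14
Reactants: 26 the sodium sulfate
Product: 28 CNP0244954.0 (free hydrogen sulfate), via sodium salt 27 (not isolated)
Conditions: H2 (1 atm), Pd(OH)2/C, THF/MeOH, 25 °C, filtration under argon; then HCl (1.0 equiv), H2O, 0 °C, C18 desalting, freeze-drying
Reagents that add atoms: none
Why: Catalytic hydrogenolysis cleaves the eight benzylic C–O bonds while the aryl sulfate S–O bonds are inert to H2 on palladium, and one equivalent of cold acid then protonates the sulfate.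

**Compound list**

1 | 2,4,6-trihydroxybenzaldehyde | O=Cc1c(O)cc(O)cc1O | starting material
2 | 2,4,6-tris(benzyloxy)benzaldehyde | O=Cc1c(OCc2ccccc2)cc(OCc2ccccc2)cc1OCc1ccccc1 | intermediate
3 | 2-(benzyloxy)-N-methoxy-N-methylacetamide | CON(C)C(=O)COCc1ccccc1 | starting material
4 | lithium (Z)-enolate of 3 (not isolated) | [Li+].[O-]/C(N(C)OC)=C\OCc1ccccc1 | intermediate
5 | 2-(benzyloxy)-3-hydroxy-N-methoxy-N-methyl-3-[2,4,6-tris(benzyloxy)phenyl]propanamide, racemic syn/anti mixture | CON(C)C(=O)C(OCc1ccccc1)C(O)c1c(OCc2ccccc2)cc(OCc2ccccc2)cc1OCc1ccccc1 | intermediate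
6 | 3-O-methanesulfonate of 5 (not isolated) | CON(C)C(=O)C(OCc1ccccc1)C(OS(C)(=O)=O)c1c(OCc2ccccc2)cc(OCc2ccccc2)cc1OCc1ccccc1 | intermediate
7 | (Z)-2-(benzyloxy)-N-methoxy-N-methyl-3-[2,4,6-tris(benzyloxy)phenyl]prop-2-enamide | CON(C)C(=O)/C(OCc1ccccc1)=C/c1c(OCc2ccccc2)cc(OCc2ccccc2)cc1OCc1ccccc1 | intermediate
8 | (Z)-3-(benzyloxy)-4-[2,4,6-tris(benzyloxy)phenyl]but-3-en-2-one | CC(=O)/C(OCc1ccccc1)=C/c1c(OCc2ccccc2)cc(OCc2ccccc2)cc1OCc1ccccc1 | intermediate
9 | (Z)-5-(benzyloxy)-1,1,1-trifluoro-6-[2,4,6-tris(benzyloxy)phenyl]hex-5-ene-2,4-dione (not isolated) | O=C(CC(=O)/C(OCc1ccccc1)=C/c1c(OCc2ccccc2)cc(OCc2ccccc2)cc1OCc1ccccc1)C(F)(F)F | intermediate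
10 | (Z)-3-(benzyloxy)-1-diazo-4-[2,4,6-tris(benzyloxy)phenyl]but-3-en-2-one | [N-]=[N+]=CC(=O)/C(OCc1ccccc1)=C/c1c(OCc2ccccc2)cc(OCc2ccccc2)cc1OCc1ccccc1 | intermediate
11 | 3,5-bis(benzyloxy)phenol | Oc1cc(OCc2ccccc2)cc(OCc2ccccc2)c1 | starting material
12 | 2,4-bis(benzyloxy)-6-hydroxybenzaldehyde | O=Cc1c(O)cc(OCc2ccccc2)cc1OCc1ccccc1 | intermediate
13 | 2,4-bis(benzyloxy)-6-(methoxymethoxy)benzaldehyde | O=Cc1c(OCOC)cc(OCc2ccccc2)cc1OCc1ccccc1 | intermediate
14 | 1,5-bis(benzyloxy)-2-ethynyl-3-(methoxymethoxy)benzene | C#Cc1c(OCOC)cc(OCc2ccccc2)cc1OCc1ccccc1 | intermediate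
15 | lithium acetylide of 14 (not isolated) | [Li+].[C-]#Cc1c(OCOC)cc(OCc2ccccc2)cc1OCc1ccccc1 | intermediate
16 | lithium 2-[2,4-bis(benzyloxy)-6-(methoxymethoxy)phenyl]ethyn-1-olate (not isolated) | [Li+].[O-]C#Cc1c(OCOC)cc(OCc2ccccc2)cc1OCc1ccccc1 | intermediate
17 | triisopropyl({[2,4-bis(benzyloxy)-6-(methoxymethoxy)phenyl]ethynyl}oxy)silane | CC(C)[Si](OC#Cc1c(OCOC)cc(OCc2ccccc2)cc1OCc1ccccc1)(C(C)C)C(C)C | intermediate
18 | (Z)-3-(benzyloxy)-4-[2,4,6-tris(benzyloxy)phenyl]buta-1,3-dien-1-one, the vinylketene (not isolated) | O=C=C/C(OCc1ccccc1)=C/c1c(OCc2ccccc2)cc(OCc2ccccc2)cc1OCc1ccccc1 | intermediate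
19 | 2-[2,4-bis(benzyloxy)-6-(methoxymethoxy)phenyl]-4-{(Z)-1-(benzyloxy)-2-[2,4,6-tris(benzyloxy)phenyl]ethenyl}-3-(triisopropylsilyloxy)cyclobut-2-en-1-one, racemic at C4 (not isolated) | O=C1C(/C(OCc2ccccc2)=C/c2c(OCc3ccccc3)cc(OCc3ccccc3)cc2OCc2ccccc2)C(O[Si](C(C)C)(C(C)C)C(C)C)=C1c1c(OCOC)cc(OCc2ccccc2)cc1OCc1ccccc1 | intermediate
20 | dienylketene from 4π opening of 19, B2=B3 bond cis, B4=B5 bond with ring C trans to B3 (not isolated) | O=C=C(c1c(OCOC)cc(OCc2ccccc2)cc1OCc1ccccc1)/C(O[Si](C(C)C)(C(C)C)C(C)C)=C\C(OCc1ccccc1)=C\c1c(OCc2ccccc2)cc(OCc2ccccc2)cc1OCc1ccccc1 | intermediate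
21 | 5-(benzyloxy)-2-[2,4-bis(benzyloxy)-6-(methoxymethoxy)phenyl]-6-[2,4,6-tris(benzyloxy)phenyl]-3-(triisopropylsilyloxy)cyclohexa-2,4-dien-1-one, racemic at C6 (not isolated) | O=C1C(c2c(OCc3ccccc3)cc(OCc3ccccc3)cc2OCc2ccccc2)C(OCc2ccccc2)=CC(O[Si](C(C)C)(C(C)C)C(C)C)=C1c1c(OCOC)cc(OCc2ccccc2)cc1OCc1ccccc1 | intermediate
22 | terphenyl phenol: B6 OH, B2 OSi(iPr)3, B4 OBn; ring A with methoxymethyl ether at its carbon 2 and benzyl ethers at its carbons 4 and 6; ring C 2,4,6-tris(OBn) | COCOc1cc(OCc2ccccc2)cc(OCc2ccccc2)c1-c1c(O[Si](C(C)C)(C(C)C)C(C)C)cc(OCc2ccccc2)c(-c2c(OCc3ccccc3)cc(OCc3ccccc3)cc2OCc2ccccc2)c1O | intermediate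
23 | ring B diol: B2 OH and B6 OH, otherwise as 22 (not isolated) | COCOc1cc(OCc2ccccc2)cc(OCc2ccccc2)c1-c1c(O)cc(OCc2ccccc2)c(-c2c(OCc3ccccc3)cc(OCc3ccccc3)cc2OCc2ccccc2)c1O | intermediate
24 | octabenzyl ether with the ring A methoxymethyl ether | COCOc1cc(OCc2ccccc2)cc(OCc2ccccc2)c1-c1c(OCc2ccccc2)cc(OCc2ccccc2)c(-c2c(OCc3ccccc3)cc(OCc3ccccc3)cc2OCc2ccccc2)c1OCc1ccccc1 | intermediate
25 | octabenzyl ether with the free ring A hydroxyl | Oc1cc(OCc2ccccc2)cc(OCc2ccccc2)c1-c1c(OCc2ccccc2)cc(OCc2ccccc2)c(-c2c(OCc3ccccc3)cc(OCc3ccccc3)cc2OCc2ccccc2)c1OCc1ccccc1 | intermediate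
26 | sodium ring A sulfate of the octabenzyl terphenyl | [Na+].[O-]S(=O)(=O)Oc1cc(OCc2ccccc2)cc(OCc2ccccc2)c1-c1c(OCc2ccccc2)cc(OCc2ccccc2)c(-c2c(OCc3ccccc3)cc(OCc3ccccc3)cc2OCc2ccccc2)c1OCc1ccccc1 | intermediate
27 | sodium salt of the target (not isolated) | [Na+].[O-]S(=O)(=O)Oc1cc(O)cc(O)c1-c1c(O)cc(O)c(-c2c(O)cc(O)cc2O)c1O | intermediate
28 | CNP0244954.0 | O=S(=O)(O)Oc1cc(O)cc(O)c1-c1c(O)cc(O)c(-c2c(O)cc(O)cc2O)c1O | target

**Step count and risks**

Total step count: 14. Longest linear sequence: 10 steps (steps 1–5 and 10–14).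

Steps most likely to fail:

1. Step 10. The vinylketene may dimerise faster than the doubly ortho-substituted siloxyalkyne captures it. The cascade may also stall before the 6π closure, which sets two fully ortho-substituted aryl rings beside the new hydroxyl. Fallback: the terphenyl would be assembled by two Suzuki–Miyaura couplings, setting out from 11 and coming back at 24. Benzylation of 11 (BnBr, K2CO3, DMF) would give 1,3,5-tris(benzyloxy)benzene F1, and one equivalent of N-bromosuccinimide (CH2Cl2, −40 °C) would convert it into 2-bromo-1,3,5-tris(benzyloxy)benzene F2. One portion of F2 would undergo bromine–lithium exchange (n-BuLi, THF, −78 °C) and borylation with B(OMe)3 to give [2,4,6-tris(benzyloxy)phenyl]boronic acid F3, while a second portion would be iodinated with N-iodosuccinimide to 1,3,5-tris(benzyloxy)-2-bromo-4-iodobenzene F4. Coupling of F3 with F4 at the carbon–iodine bond (Pd(OAc)2, 2-dicyclohexylphosphino-2',6'-dimethoxybiphenyl, K3PO4, toluene/water) would give 3-bromo-2,2',4,4',6,6'-hexakis(benzyloxy)-1,1'-biphenyl F5, which holds rings B and C. For ring A, 11 would be protected (NaH, MOMCl) as 1,3-bis(benzyloxy)-5-(methoxymethoxy)benzene F6; directed ortho-lithiation between the acetal and a benzyloxy group (n-BuLi, THF, 0 °C), trapped with 2-isopropoxy-4,4,5,5-tetramethyl-1,3,2-dioxaborolane, would give 2-[2,4-bis(benzyloxy)-6-(methoxymethoxy)phenyl]-4,4,5,5-tetramethyl-1,3,2-dioxaborolane F7. A second coupling of F7 with F5 under the same catalyst would return to the route at 24; steps 12 to 14 follow unchanged.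

2. Step 9. Oxygen transfer from the peroxide to the hindered, electron-rich acetylide may be incomplete, and the acid-sensitive ynol silyl ether may hydrolyse during isolation. Fallback: ynolate 16 would be generated by a Kowalski-type rearrangement, setting out from 13 and coming back at 17. Addition of LiCHBr2 (CH2Br2, LiN(iPr)2, THF, −78 °C) to 13 would give 1-[2,4-bis(benzyloxy)-6-(methoxymethoxy)phenyl]-2,2-dibromoethan-1-ol F8, and Dess–Martin oxidation would give 1-[2,4-bis(benzyloxy)-6-(methoxymethoxy)phenyl]-2,2-dibromoethan-1-one F9. Enolisation of F9 with LiN(SiMe3)2 and then n-BuLi (−78 → 0 °C) would give 16 by bromine–lithium exchange and 1,2-aryl shift; O-silylation with iPr3SiOTf would rejoin the route at 17.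

3. Step 14. Hydrogenolysis of the two flanked benzyl ethers on ring B may be slow, and the sulfate monoester may be lost by S–O hydrolysis during long reaction times or on acidification. Fallback: the sulfate would be carried through the hydrogenolysis as a neutral diester, setting out from 25 and coming back at 27. Deprotonation of 25 (NaN(SiMe3)2, THF, −78 °C) and reaction with neopentyl chlorosulfate would give the neopentyl ring A sulfate of the octabenzyl terphenyl F10. Hydrogenolysis (H2, Pd(OH)2/C) would give the neopentyl ring A sulfate of the free octaphenol F11, and dealkylation with NaN3 (DMF, 70 °C) would return to the route at 27, which is protonated as in step 14.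

Further compounds
F1 | step 10 | 1,3,5-tris(benzyloxy)benzene | c1c(OCc2ccccc2)cc(OCc2ccccc2)cc1OCc1ccccc1
F2 | step 10 | 2-bromo-1,3,5-tris(benzyloxy)benzene | Brc1c(OCc2ccccc2)cc(OCc2ccccc2)cc1OCc1ccccc1
F3 | step 10 | [2,4,6-tris(benzyloxy)phenyl]boronic acid | OB(O)c1c(OCc2ccccc2)cc(OCc2ccccc2)cc1OCc1ccccc1
F4 | step 10 | 1,3,5-tris(benzyloxy)-2-bromo-4-iodobenzene | Brc1c(OCc2ccccc2)cc(OCc2ccccc2)c(I)c1OCc1ccccc1
F5 | step 10 | 3-bromo-2,2',4,4',6,6'-hexakis(benzyloxy)-1,1'-biphenyl | Brc1c(OCc2ccccc2)cc(OCc2ccccc2)c(-c2c(OCc3ccccc3)cc(OCc3ccccc3)cc2OCc2ccccc2)c1OCc1ccccc1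
F6 | step 10 | 1,3-bis(benzyloxy)-5-(methoxymethoxy)benzene | COCOc1cc(OCc2ccccc2)cc(OCc2ccccc2)c1
F7 | step 10 | 2-[2,4-bis(benzyloxy)-6-(methoxymethoxy)phenyl]-4,4,5,5-tetramethyl-1,3,2-dioxaborolane | COCOc1cc(OCc2ccccc2)cc(OCc2ccccc2)c1B1OC(C)(C)C(C)(C)O1
F8 | step 9 | 1-[2,4-bis(benzyloxy)-6-(methoxymethoxy)phenyl]-2,2-dibromoethan-1-ol | OC(C(Br)Br)c1c(OCOC)cc(OCc2ccccc2)cc1OCc1ccccc1
F9 | step 9 | 1-[2,4-bis(benzyloxy)-6-(methoxymethoxy)phenyl]-2,2-dibromoethan-1-one | O=C(C(Br)Br)c1c(OCOC)cc(OCc2ccccc2)cc1OCc1ccccc1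
F10 | step 14 | neopentyl ring A sulfate of the octabenzyl terphenyl | CC(C)(C)COS(=O)(=O)Oc1cc(OCc2ccccc2)cc(OCc2ccccc2)c1-c1c(OCc2ccccc2)cc(OCc2ccccc2)c(-c2c(OCc3ccccc3)cc(OCc3ccccc3)cc2OCc2ccccc2)c1OCc1ccccc1
F11 | step 14 | neopentyl ring A sulfate of the free octaphenol | CC(C)(C)COS(=O)(=O)Oc1cc(O)cc(O)c1-c1c(O)cc(O)c(-c2c(O)cc(O)cc2O)c1O
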